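The rate constants were drawn at random within sensible limits.

The product is chain length: how long are the chains when this flask stops? No step removes a living end, so chains begun equal c(living end), and the length is c(monomer in chains) over c(living end). I call the steps starting, growth and capping, in the order written.

free monomer 1.0 M; initiator 50 mM; time 5.0 min

    free monomer + initiator → living end + monomer in chains (k1 = 0.0098 /M/s)
    free monomer + living end → monomer in chains + living end, rate k2*[living end]*[free monomer] (k2 = 0.20 /M/s)
    initiator + monomer in chains → spent initiator (k3 = 0.070 /M/s)

- the average divides the monomer in chains by the number of chains begun, living and dead together
- run time (flask): 5.0 min

* whether the average number of monomer units in a chain (chains begun, living or dead) reaches 8.0 by 5.0 min (no / yes)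
* average number of monomer units in a chain (chains begun, living or dead) at 5.0 min

Two numbers clash: the capping constant 0.070 /M/s is 7.14 times the starting constant 0.0098 /M/s, yet this flask begins chains at once. But capping runs on c(monomer in chains), charged at nothing, and starting runs on c(free monomer), so capping catches up when their ratio reaches 0.140.

I hold free monomer and initiator at their charge and integrate: c(living end) grows with t, c(monomer in chains) with the square of t. The early length is one plus half the growth constant times c(free monomer) times t, which reaches 8.0 at 1.17 min. The ratio gives 0.891 min, the handover time, when capping matches starting: the square root of two over growth constant, capping constant and both charges, with the starting constant cancelled.

Reckoned with starting as the one draw on initiator, 40.8% of its charge has gone into chains by then, which puts c(living end) near 0.0204 M. Holding that count makes free monomer decay pseudo-first-order, and the length at 5.0 min comes to 34.6. I expect that estimate to run high: in this reckoning 59.2% of the initiator is still unused at the handover time, and some of it can still begin chains.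

The forecast says yes and 27.5, between 26 and 29, holding that “only about a fifth of it still starts chains”; its length is lower than mine.

The simulation gives yes, at 1.16 min, and a length of 27.5.

At 2.13 min, past the handover time of 0.891 min, starting uses initiator at 0.23 of the rate of capping. This flask holds c(living end) 0.0267 M at 5.00 min, equal to 53.4% of the initiator charged. In a flask with half the initiator, the reckoned handover time moves to 1.26 min, and the share of its charge reckoned as going into chains by then, again with starting as the one draw, rises to 52.3%. That flask ends at a length of 34.6.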